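I began with an easy step: a first-order loss halves a quantity in a fixed time, whatever amount it starts from.

- north: L 0.25 M; run made earlier
- flask: L 0.50 M; time 25 h

north run (percent of the L charged)

| time / h | J / % | X / % |
|---|---|---|
| 0.667 | 57 | 9 |
| 2.00 | 44 | 12 |
| 3.00 | 22 | 9 |
| 5.00 | 8 | 9 |

(each reading ± 2 percentage points)

- ratio of J to X at 5.0 min
- ratio of J to X at 1.5 h
- ratio of J to X at 25 h
- which of J and X there is more of at 25 h

- solid, in amounts per volume of the solution: L
- steps under discussion: D <-> Z; D -> J; Z -> X; J <-> X; L <-> D; J <-> G; Z -> E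
- at the start none of L is in solution

**Main step.** I took D → J first, by itself: it makes J and no X. The north run read 57% of J at 0.667 h.

**Adding drain.** North's J then fell from 44% at 2.00 h to 8% at 5.00 h. Read as first order, that is cJ losing 0.568 h⁻¹, which gives a drain time of 1.22 h, the half-life of J as read off these two north readings. The asked times are 0.0683, 1.23 and 20.5 drain times, so 5.0 min falls well inside the first one, and 25 h lies far beyond it.

**Adding X.** North's X stayed between 9% and 12%. My first round, the drain by itself, reckoned J from north's reading of 8% at 5.00 h down to <0.001% at 25 h.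

**Second round.** I put that figure back in. By north's reading, 92.0% of the charge stood outside J at 5.00 h, far more than that figure, so I kept the back steps J <- X and J <- G. I therefore expected a floor under cJ, with X ahead: north's last readings had 9% of X against 8% of J, with J falling. The readings gave me no height for that floor.

**The forecast.** It gave 8, 5 and 0.4, with X ahead, and held that “Charge shouldn't matter” at the late time.

**The result.** The flask gave 9.51, 4.40 and 0.424, with X ahead, 9.44% against 4.01% of J. At 25.0 h, J was made 1.00 times as fast as it was used, each step taken net. The drain time would have carried the flask's 32.7% of J at 2.50 h down to 0.112% at 12.5 h, but the flask held 4.13%.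

    D ⇌ Z (K = 0.0120, k = 2.00 × 10⁻⁴ s⁻¹)
    D → J (k = 5.80 × 10⁻⁴ s⁻¹)
    Z → X (k = 0.00930 s⁻¹)
    J ⇌ X (K = 0.740, k = 3.90 × 10⁻⁶ s⁻¹)
    L ⇌ D, rate k5*(cs5 - [D]) while solid is left; crystals form when [D] > cs5 (solubility = 0.490 M, k = 0.0110 s⁻¹)
    J ⇌ G (K = 23.0, k = 1.40 × 10⁻⁴ s⁻¹)
    Z → E (k = 2.00 × 10⁻⁷ s⁻¹)

**Second flask.** Taking the drain time as independent of the charge, a neighbour flask charged 1.2 M of L also reaches 20.5 drain times by 25 h, so I expected the flask's 0.424 again. It gave 0.423, with 9.47% of X.

The earlier runs and the new flask are calculated for an exercise; the scatter is artificial.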